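## Retrosynthetic overview

1. Target 28 ⇐ removal of three silyl groups from 27 ⇐ ionic hydrogenation of the C9' methyl acetal 26.
2. Feature used: in the endo,endo-furofuran, C7' (bearing ring B) sits between the ring 2 oxygen and C8', and C8' becomes the β-carbon of a C8'=C9' enol ether when ring 1 (C7–O–C9'–C8'–C8) is written as a 2,3-dihydrofuran. Ring 2 (C7'–O–C9–C8–C8') is therefore cut at O–C7' and C7'–C8' into dihydrofuran alcohol 15 and aryl acetal 24.
3. 15 (ring 1) ⇐ lactol dehydration ⇐ ozonolysis ⇐ anti-aldol adduct of a pent-4-enoyl oxazolidinone with silylated vanillin (C7/C8 cis).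
4. 24 (cis-dihydrobenzofuran) ⇐ enantioselective benzylic C–H insertion of an aryl diazoacetate assembled from 5-iodovanillin, silylated vanillyl alcohol and ethyl diazoacetate.
5. Ring order: ring 1 and the dihydrobenzofuran are made in separate branches; ring 2 is closed last, in the coupling step.

Key step: step 16

Remark: lignan numbering is used for the furofuran (C7/C8/C9 on the ring A side, C7'/C8'/C9' on the ring B side). Ar = 4-(tert-butyldimethylsilyloxy)-3-methoxyphenyl, TBS = tert-butyldimethylsilyl, TMS = trimethylsilyl. Lactol 12, mesylate 13, ozonide 10 and mixed acetal 25 are epimer mixtures at the one undefined centre. 26 is drawn as the exo-methoxy epimer, but either C9' epimer serves because step 17 removes that centre.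

## Route

Step 1
Reactants: 1 vanillin
Product: 2 4-(TBS-oxy)-3-methoxybenzaldehyde
Conditions: TBSCl, imidazole, DMF, 0 °C to rt
Reagents that add atoms: tert-butyldimethylsilyl chloride, CC(C)(C)[Si](C)(C)Cl
Why: Imidazole-promoted silyl ether formation masks the phenol for the enolate, hydride and Lewis acid steps that follow.

Step 2
Reactants: 3 (S)-4-benzyloxazolidin-2-one; 4 pent-4-enoyl chloride
Product: 5 (S)-4-benzyl-3-(pent-4-enoyl)oxazolidin-2-one
Conditions: Et3N, DMAP (cat.), CH2Cl2, 0 °C to rt
Reagents that add atoms: none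
Why: DMAP-catalysed N-acylation of the oxazolidinone by the acid chloride gives the imide needed for auxiliary-controlled enolisation.

Step 3
Reactants: 5 (S)-4-benzyl-3-(pent-4-enoyl)oxazolidin-2-one; 2 4-(TBS-oxy)-3-methoxybenzaldehyde
Product: 7 anti-aldol imide (S)-4-benzyl-3-[(2R)-2-{(S)-Ar(hydroxy)methyl}pent-4-enoyl]oxazolidin-2-one, via O-trimethylsilyl aldol adduct 6 (not isolated)
Conditions: MgCl2 (0.2 equiv), Et3N, TMSCl, EtOAc, rt; then MeOH, TFA (cat.), rt
Reagents that add atoms: none
Why: Evans MgCl2-catalysed anti-aldol reaction, in which the chelated (Z)-magnesium enolate of the (S)-benzyl imide adds to the non-enolisable aldehyde through a boat-like transition state on the face away from the benzyl group and silyl trapping makes the addition irreversible, should set C8 as R and C7 as S (anti, the relationship that becomes cis in ring 1) before mild methanolysis removes the TMS group.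

Step 4
Reactants: 7 anti-aldol imide
Product: 8 (1S,2S)-2-allyl-1-Ar-propane-1,3-diol
Conditions: LiBH4, MeOH (1 equiv), THF, 0 °C
Reagents that add atoms: none
Why: Reductive cleavage of the N-acyl oxazolidinone by LiBH4 gives the primary C9 alcohol without touching the two stereocentres, the alkene or the aryl silyl ether, and releases the auxiliary.

Step 5
Reactants: 8 (1S,2S)-2-allyl-1-Ar-propane-1,3-diol
Product: 9 (2S)-2-{(S)-Ar(hydroxy)methyl}pent-4-en-1-yl pivalate
Conditions: PivCl, pyridine, CH2Cl2, −20 to 0 °C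
Reagents that add atoms: pivaloyl chloride, CC(C)(C)C(=O)Cl
Why: Sterically controlled acylation with the bulky acid chloride esterifies the primary C9 hydroxyl and leaves the hindered benzylic C7 hydroxyl free to become the ring 1 oxygen.

Step 6
Reactants: 9 (2S)-2-{(S)-Ar(hydroxy)methyl}pent-4-en-1-yl pivalate
Product: 12 lactol [(2S,3S)-2-Ar-5-hydroxytetrahydrofuran-3-yl]methyl pivalate, via ozonide 10 (not isolated), via hydroxy aldehyde 11 (not isolated)
Conditions: O3, CH2Cl2, −78 °C (stopped at first persistent blue); then PPh3, −78 °C to rt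
Reagents that add atoms: ozone, [O-][O+]=O
Why: Criegee ozonolysis of the terminal alkene (much faster than attack on the arene) and phosphine reduction unveil the C9' aldehyde, which the C7 hydroxyl captures at once as the five-membered lactol that is ring 1.

Step 7
Reactants: 12 lactol
Product: 14 [(2S,3S)-2-Ar-2,3-dihydrofuran-3-yl]methyl pivalate, via anomeric mesylate 13 (not isolated)
Conditions: MsCl, Et3N (excess), CH2Cl2, −40 °C to 40 °C
Reagents that add atoms: none
Why: Lactol dehydration by mesylation and amine-induced elimination through the ring oxocarbenium ion can only remove a proton from C8', giving the C8'=C9' enol ether under basic conditions that preserve C7 and C8.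

Step 8
Reactants: 14 dihydrofuran pivalate
Product: 15 [(2S,3S)-2-Ar-2,3-dihydrofuran-3-yl]methanol
Conditions: i-Bu2AlH, CH2Cl2, −78 °C; aq. potassium sodium tartrate
Reagents that add atoms: none
Why: Reductive ester cleavage at low temperature frees the C9 hydroxyl without acid or alkoxide, so the enol ether and the aryl silyl ether survive.

Step 9
Reactants: 2 4-(TBS-oxy)-3-methoxybenzaldehyde
Product: 16 [4-(TBS-oxy)-3-methoxyphenyl]methanol
Conditions: NaBH4, MeOH/THF, 0 °C
Reagents that add atoms: none
Why: Borohydride reduction of the aldehyde gives the benzylic alcohol that will supply C2 and the C2 aryl group of the dihydrobenzofuran.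

Step 10
Reactants: 16 [4-(TBS-oxy)-3-methoxyphenyl]methanol; 17 5-iodovanillin
Product: 18 4-{[4-(TBS-oxy)-3-methoxybenzyl]oxy}-3-iodo-5-methoxybenzaldehyde
Conditions: PPh3, DIAD, THF, 0 °C to rt
Reagents that add atoms: none
Why: Mitsunobu etherification alkylates the acidic phenol (para-formyl, ortho-iodo) with the activated primary benzylic alcohol under neutral conditions, avoiding a labile para-silyloxybenzyl halide and carbonate bases that would cleave the aryl silyl ether.

Step 11
Reactants: 18 iodoaryl ether aldehyde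
Product: 19 dimethyl acetal of 18
Conditions: HC(OMe)3, PPTS (cat.), MeOH, rt; Et3N quench
Reagents that add atoms: trimethyl orthoformate, COC(OC)OC; methanol, CO
Why: Acid-catalysed acetalisation with the orthoformate as water scavenger installs the dimethyl acetal, which protects the aldehyde through the carbenoid and hydride steps and is the electrophile of the key step.

Step 12
Reactants: 19 iodoaryl dimethyl acetal; 20 ethyl diazoacetate
Product: 21 ethyl 2-diazo-2-[2-{[4-(TBS-oxy)-3-methoxybenzyl]oxy}-5-(dimethoxymethyl)-3-methoxyphenyl]acetate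
Conditions: Pd(PPh3)4 (5 mol %), Ag2CO3 (0.5 equiv), Et3N, toluene, rt
Reagents that add atoms: none
Why: Palladium-catalysed cross-coupling of an aryl iodide with an acceptor diazoacetate (oxidative addition, silver- and base-assisted palladation of the diazo carbon, reductive elimination with the diazo group retained) gives the donor/acceptor diazo ester in one step.

Step 13
Reactants: 21 aryl diazoacetate
Product: 22 ethyl (2S,3R)-2-Ar-5-(dimethoxymethyl)-7-methoxy-2,3-dihydrobenzofuran-3-carboxylate (cis)
Conditions: Rh2(R-PTTL)4 [tetrakis(N-phthaloyl-(R)-tert-leucinato)dirhodium] (1–2 mol %), toluene, −78 to −60 °C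
Reagents that add atoms: none
Why: Enantioselective intramolecular 1,5 C–H insertion of the rhodium donor/acceptor carbenoid into the benzylic ether C–H forms C2–C3, with the concerted hydride-transfer-like transition state in the chiral carboxylate pocket placing aryl and ester cis under kinetic control; the (R)-catalyst is chosen because, by analogy with simpler 2-benzyloxyphenyl diazoacetates, the (S)-catalyst is expected to favour the (2R,3S) series.

Step 14
Reactants: 22 cis ester
Product: 23 [(2S,3S)-2-Ar-5-(dimethoxymethyl)-7-methoxy-2,3-dihydrobenzofuran-3-yl]methanol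
Conditions: i-Bu2AlH (excess), CH2Cl2, −78 to −40 °C; aq. potassium sodium tartrate
Reagents that add atoms: none
Why: Low-temperature hydride reduction of the ester to the primary alcohol avoids the basic conditions that would epimerise the cis ester at C3 to the trans isomer, and the acetal and aryl silyl ether are inert.

Step 15
Reactants: 23 cis alcohol
Product: 24 (2S,3S)-2-Ar-3-(TBS-oxymethyl)-5-(dimethoxymethyl)-7-methoxy-2,3-dihydrobenzofuran
Conditions: TBSCl, imidazole, DMF, 0 °C to rt
Reagents that add atoms: tert-butyldimethylsilyl chloride, CC(C)(C)[Si](C)(C)Cl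
Why: Silyl ether formation removes the only hydroxyl that could compete with the C9 hydroxyl of 15 for the acetal in the key step.

Step 16
Reactants: 15 [(2S,3S)-2-Ar-2,3-dihydrofuran-3-yl]methanol; 24 cis-dihydrobenzofuran dimethyl acetal
Product: 26 C9'-methoxy endo,endo-furofuran acetal (7S,8S,7'S,8'R,9'S), via mixed methyl acetal 25 (not isolated)
Conditions: TMSOTf (0.2 equiv), CH2Cl2, −78 °C, short reaction time; Et3N quench at −78 °C
Reagents that add atoms: none
Why: TMSOTf ionises the dimethyl acetal of 24, the C9 hydroxyl of 15 exchanges in to give mixed acetal 25, and renewed ionisation gives the (E)-oxocarbenium ion ArCH=O(+)–C9, whose carbon C7' is attacked by enol ether carbon C8' while the methanol set free caps the new C9' oxocarbenium ion. The closest known reaction type is the intramolecular Mukaiyama–Prins (oxocarbenium–enol ether) annulation of cis-2-aryl-3-hydroxymethyl-2,3-dihydrofurans with aryl aldehyde dimethyl acetals, which is established for endo,endo-furofuran acetals. Ring 2 (C7'–O–C9–C8–C8') closes 5-endo-trig with respect to the C7'=O(+) bond and exo with respect to the C8'=C9' bond. C8' is set by the one-carbon tether, which lets C7' reach only the face of the dihydrofuran that carries C9 (cis ring fusion), and C9' is set by methanol adding from the convex face, although that centre is erased in step 17. C7' is set by the (E) geometry of the ion (aryl anti to C9) together with a synclinal, compact alignment of C7'=O(+) over C8'=C9', which keeps the charge moving to C9'–O1 close to the ring 2 oxygen and the aryl face and turns ring B to the concave, endo side. The selectivity needed is this kinetic endo placement with intact benzylic ethers at C7, C7' and C2 of the dihydrobenzofuran, and it is secured by the cis C7/C8 relationship of 15, low temperature, substoichiometric acid and a cold amine quench before equilibration to the exo isomer can begin.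

Step 17
Reactants: 26 C9'-methoxy furofuran acetal
Product: 27 tris-TBS ether of the target (7S,8S,7'S,8'S)
Conditions: Et3SiH, BF3·OEt2, CH2Cl2, −78 °C; Et3N then aq. NaHCO3, cold
Reagents that add atoms: none
Why: Ionic hydrogenation (Lewis acid ionisation of the C9' acetal to the ring 1 oxocarbenium ion, then hydride transfer from the silane) removes the anomeric oxygen, and at −78 °C the acetal should ionise far faster than the benzylic ethers, so C7, C7' and the cis-dihydrobenzofuran keep their configuration.

Step 18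
Reactants: 27 tris-TBS ether
Product: 28 target CNP0303197.1
Conditions: Bu4NF, AcOH (1:1), THF, 0 °C to rt
Reagents that add atoms: none
Why: Fluoride-mediated desilylation buffered with acetic acid removes the two aryl and one alkyl silyl ethers while avoiding a free phenoxide para to the benzylic ethers and any strong acid that would epimerise the endo aryl groups.

## Compound list

1 | vanillin | COc1cc(C=O)ccc1O | starting material
2 | 4-(tert-butyldimethylsilyloxy)-3-methoxybenzaldehyde | COc1cc(C=O)ccc1O[Si](C)(C)C(C)(C)C | intermediate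
3 | (S)-4-benzyloxazolidin-2-one | O=C1N[C@@H](Cc2ccccc2)CO1 | starting material
4 | pent-4-enoyl chloride | C=CCCC(=O)Cl | starting material
5 | (S)-4-benzyl-3-(pent-4-enoyl)oxazolidin-2-one | C=CCCC(=O)N1[C@@H](Cc2ccccc2)COC1=O | intermediate
6 | O-trimethylsilyl aldol adduct, (S)-4-benzyl-3-[(2R)-2-{(S)-Ar(trimethylsilyloxy)methyl}pent-4-enoyl]oxazolidin-2-one | C=CC[C@H]([C@H](O[Si](C)(C)C)c1ccc(O[Si](C)(C)C(C)(C)C)c(OC)c1)C(=O)N1[C@@H](Cc2ccccc2)COC1=O | intermediate
7 | anti-aldol imide, (S)-4-benzyl-3-[(2R)-2-{(S)-Ar(hydroxy)methyl}pent-4-enoyl]oxazolidin-2-one | C=CC[C@H]([C@H](O)c1ccc(O[Si](C)(C)C(C)(C)C)c(OC)c1)C(=O)N1[C@@H](Cc2ccccc2)COC1=O | intermediate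
8 | (1S,2S)-2-allyl-1-Ar-propane-1,3-diol | C=CC[C@H]([C@H](O)c1ccc(O[Si](C)(C)C(C)(C)C)c(OC)c1)CO | intermediate
9 | (2S)-2-{(S)-Ar(hydroxy)methyl}pent-4-en-1-yl pivalate | C=CC[C@H]([C@H](O)c1ccc(O[Si](C)(C)C(C)(C)C)c(OC)c1)COC(=O)C(C)(C)C | intermediate
10 | ozonide of 9 (3-substituted 1,2,4-trioxolane) | O1OC(C[C@H]([C@H](O)c2ccc(O[Si](C)(C)C(C)(C)C)c(OC)c2)COC(=O)C(C)(C)C)OC1 | intermediate
11 | (3S,4S)-4-Ar-4-hydroxy-3-(pivaloyloxymethyl)butanal | O=CC[C@H]([C@H](O)c1ccc(O[Si](C)(C)C(C)(C)C)c(OC)c1)COC(=O)C(C)(C)C | intermediate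
12 | [(2S,3S)-2-Ar-5-hydroxytetrahydrofuran-3-yl]methyl pivalate (lactol, both anomers) | OC1C[C@@H](COC(=O)C(C)(C)C)[C@@H](c2ccc(O[Si](C)(C)C(C)(C)C)c(OC)c2)O1 | intermediate
13 | anomeric mesylate of 12 | CS(=O)(=O)OC1C[C@@H](COC(=O)C(C)(C)C)[C@@H](c2ccc(O[Si](C)(C)C(C)(C)C)c(OC)c2)O1 | intermediate
14 | [(2S,3S)-2-Ar-2,3-dihydrofuran-3-yl]methyl pivalate | COc1cc([C@H]2OC=C[C@H]2COC(=O)C(C)(C)C)ccc1O[Si](C)(C)C(C)(C)C | intermediate
15 | [(2S,3S)-2-Ar-2,3-dihydrofuran-3-yl]methanol (cis) | COc1cc([C@H]2OC=C[C@H]2CO)ccc1O[Si](C)(C)C(C)(C)C | intermediate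
16 | [4-(tert-butyldimethylsilyloxy)-3-methoxyphenyl]methanol | COc1cc(CO)ccc1O[Si](C)(C)C(C)(C)C | intermediate
17 | 5-iodovanillin (4-hydroxy-3-iodo-5-methoxybenzaldehyde) | COc1cc(C=O)cc(I)c1O | starting material
18 | 4-{[4-(TBS-oxy)-3-methoxybenzyl]oxy}-3-iodo-5-methoxybenzaldehyde | COc1cc(C=O)cc(I)c1OCc1ccc(O[Si](C)(C)C(C)(C)C)c(OC)c1 | intermediate
19 | dimethyl acetal of 18 | COC(OC)c1cc(I)c(OCc2ccc(O[Si](C)(C)C(C)(C)C)c(OC)c2)c(OC)c1 | intermediate
20 | ethyl diazoacetate | CCOC(=O)C=[N+]=[N-] | starting material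
21 | ethyl 2-diazo-2-[2-{[4-(TBS-oxy)-3-methoxybenzyl]oxy}-5-(dimethoxymethyl)-3-methoxyphenyl]acetate | CCOC(=O)C(=[N+]=[N-])c1cc(C(OC)OC)cc(OC)c1OCc1ccc(O[Si](C)(C)C(C)(C)C)c(OC)c1 | intermediate
22 | ethyl (2S,3R)-2-Ar-5-(dimethoxymethyl)-7-methoxy-2,3-dihydrobenzofuran-3-carboxylate (cis) | COC(OC)c1cc(OC)c2c(c1)[C@@H](C(=O)OCC)[C@@H](c1ccc(O[Si](C)(C)C(C)(C)C)c(OC)c1)O2 | intermediate
23 | [(2S,3S)-2-Ar-5-(dimethoxymethyl)-7-methoxy-2,3-dihydrobenzofuran-3-yl]methanol (cis) | COC(OC)c1cc(OC)c2c(c1)[C@@H](CO)[C@@H](c1ccc(O[Si](C)(C)C(C)(C)C)c(OC)c1)O2 | intermediate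
24 | (2S,3S)-2-Ar-3-(TBS-oxymethyl)-5-(dimethoxymethyl)-7-methoxy-2,3-dihydrobenzofuran (cis) | COC(OC)c1cc(OC)c2c(c1)[C@@H](CO[Si](C)(C)C(C)(C)C)[C@@H](c1ccc(O[Si](C)(C)C(C)(C)C)c(OC)c1)O2 | intermediate
25 | mixed methyl acetal, C9–O–CH(OMe)–(ring B aryl) ether of 15 | COc1cc([C@H]2OC=C[C@H]2COC(OC)c2cc(OC)c3c(c2)[C@@H](CO[Si](C)(C)C(C)(C)C)[C@@H](c2ccc(O[Si](C)(C)C(C)(C)C)c(OC)c2)O3)ccc1O[Si](C)(C)C(C)(C)C | intermediate
26 | C9'-methoxy endo,endo-furofuran acetal (7S,8S,7'S,8'R,9'S), tris-TBS | COc1cc([C@H]2O[C@H](OC)[C@@H]3[C@H]2CO[C@@H]3c2cc(OC)c3c(c2)[C@@H](CO[Si](C)(C)C(C)(C)C)[C@@H](c2ccc(O[Si](C)(C)C(C)(C)C)c(OC)c2)O3)ccc1O[Si](C)(C)C(C)(C)C | intermediate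
27 | tris-TBS ether of the target (7S,8S,7'S,8'S; dihydrobenzofuran 2S,3S) | COc1cc([C@H]2OC[C@@H]3[C@H]2CO[C@@H]3c2cc(OC)c3c(c2)[C@@H](CO[Si](C)(C)C(C)(C)C)[C@@H](c2ccc(O[Si](C)(C)C(C)(C)C)c(OC)c2)O3)ccc1O[Si](C)(C)C(C)(C)C | intermediate
28 | CNP0303197.1 | COc1cc([C@H]2OC[C@@H]3[C@H]2CO[C@@H]3c2cc(OC)c3c(c2)[C@@H](CO)[C@@H](c2ccc(O)c(OC)c2)O3)ccc1O | target

## Step count and risks

Total steps: 18. Longest linear sequence: 11 steps (1, 9, 10, 11, 12, 13, 14, 15, 16, 17, 18). The dihydrofuran branch (1, 3–8, with 2 as a side step) joins at step 16.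

Most likely to fail:

**1. Step 16 (key annulation).** The process at risk is loss of kinetic control. The silyl triflate can ionise the para-silyloxybenzylic C–O bonds: C7–O1 of the dihydrofuran, the new C7'–O bond, and above all C2–O of the cis-dihydrobenzofuran carried by 24. Ring B would then relax to the exo position or the dihydrobenzofuran would drift to trans. Intermolecular acetalisation of the enol ether may also outrun exchange at the bulky acetal.

Fallback: the order of ring construction is inverted, so that the furofuran is closed with the simple iodoaryl acetal and the acid-sensitive cis-dihydrobenzofuran is built afterwards under non-acidic conditions. It sets out from 15 and 19 and comes back to the route at 28. The same TMSOTf annulation should give the iodoaryl C9'-methoxy furofuran acetal F1 , which carries the 3-iodo-5-methoxy-4-(silyloxybenzyloxy)phenyl group at C7'. Et3SiH/BF3·OEt2 at −78 °C should reduce F1 to the iodoaryl endo,endo-furofuran F2 . Coupling of F2 with 20 under Pd(PPh3)4/Ag2CO3 should give the furofuran aryl diazoacetate F3 . Rh2(R-PTTL)4 insertion should then convert F3 into the furofuran cis-dihydrobenzofuran ethyl ester F4 . i-Bu2AlH should reduce F4 to the bis-aryl-TBS primary alcohol F5 . Bu4NF/AcOH should remove the two aryl silyl groups of F5 and the route is rejoined at 28.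

**2. Step 13 (carbenoid C–H insertion).** The process at risk is insufficient enantiofacial discrimination, because both positions ortho to the ether oxygen are substituted and twist the benzyl ether out of the aryl plane. Partial stepwise hydride transfer at the strongly donor-substituted benzylic carbon would also erode cis selectivity.

Fallback: control is moved from the catalyst to separation of covalent diastereomers. It sets out from 21, which is cyclised and reduced as in steps 13 and 14 whatever enantiomeric purity is reached, and it comes back to the route at 23. The scalemic alcohol 23 is esterified with (S)-O-methylmandelic acid (carbodiimide, DMAP) to give the (2S,3S)-alcohol (S)-O-methylmandelate F6 . F6 is separated from its diastereomer and from any trans material by chromatography or crystallisation. i-Bu2AlH cleavage of pure F6 returns the route to 23 in enantiopure form.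

**3. Step 12 (aryl iodide–diazoacetate coupling).** The process at risk is slow palladation of the diazo carbon next to the bulky ortho-benzyloxy group, so that decomposition of the diazo ester on palladium (dinitrogen loss, carbene dimerisation) outruns coupling.

Fallback: the diazo group is introduced after the C–C bond is made. It sets out from 19 and comes back to the route at 21. Palladium-catalysed Negishi-type coupling with the Reformatsky reagent BrZnCH2CO2Et (Pd2(dba)3 [tris(dibenzylideneacetone)dipalladium], P(t-Bu)3, THF, rt) should give the arylacetate ethyl 2-[2-{[4-(TBS-oxy)-3-methoxybenzyl]oxy}-5-(dimethoxymethyl)-3-methoxyphenyl]acetate F7 . Regitz diazo transfer to F7 (4-acetamidobenzenesulfonyl azide, DBU, MeCN) then returns the route to 21.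

## Further compounds

F1 | step 16 | C9'-methoxy endo,endo-furofuran acetal with 3-iodo-5-methoxy-4-{[4-(TBS-oxy)-3-methoxybenzyl]oxy}phenyl at C7' | COc1cc([C@H]2O[C@H](OC)[C@@H]3[C@H]2CO[C@@H]3c2cc(I)c(OCc3ccc(O[Si](C)(C)C(C)(C)C)c(OC)c3)c(OC)c2)ccc1O[Si](C)(C)C(C)(C)C
F2 | step 16 | iodoaryl endo,endo-furofuran (C9' reduced) | COc1cc([C@H]2OC[C@@H]3[C@H]2CO[C@@H]3c2cc(I)c(OCc3ccc(O[Si](C)(C)C(C)(C)C)c(OC)c3)c(OC)c2)ccc1O[Si](C)(C)C(C)(C)C
F3 | step 16 | furofuran aryl diazoacetate (ethyl ester) | COc1cc([C@H]2OC[C@@H]3[C@H]2CO[C@@H]3c2cc(C(=[N+]=[N-])C(=O)OCC)c(OCc3ccc(O[Si](C)(C)C(C)(C)C)c(OC)c3)c(OC)c2)ccc1O[Si](C)(C)C(C)(C)C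
F4 | step 16 | furofuran with cis-(2S,3R)-dihydrobenzofuran ethyl ester, bis-aryl-TBS | COc1cc([C@H]2OC[C@@H]3[C@H]2CO[C@@H]3c2cc(OC)c3c(c2)[C@@H](C(=O)OCC)[C@@H](c2ccc(O[Si](C)(C)C(C)(C)C)c(OC)c2)O3)ccc1O[Si](C)(C)C(C)(C)C
F5 | step 16 | bis-aryl-TBS ether of the target (free primary alcohol) | COc1cc([C@H]2OC[C@@H]3[C@H]2CO[C@@H]3c2cc(OC)c3c(c2)[C@@H](CO)[C@@H](c2ccc(O[Si](C)(C)C(C)(C)C)c(OC)c2)O3)ccc1O[Si](C)(C)C(C)(C)C
F6 | step 13 | (S)-O-methylmandelate of (2S,3S)-alcohol 23 | COC(OC)c1cc(OC)c2c(c1)[C@@H](COC(=O)[C@@H](OC)c1ccccc1)[C@@H](c1ccc(O[Si](C)(C)C(C)(C)C)c(OC)c1)O2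
F7 | step 12 | ethyl 2-[2-{[4-(TBS-oxy)-3-methoxybenzyl]oxy}-5-(dimethoxymethyl)-3-methoxyphenyl]acetate | CCOC(=O)Cc1cc(C(OC)OC)cc(OC)c1OCc1ccc(O[Si](C)(C)C(C)(C)C)c(OC)c1
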